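Count the catalyst.

all flasks: substrate 0.50 M; precatalyst 5.0 mM; time 30 s

| charge | temperature | remark |
|---|---|---|
| birch | 75 °C |  |
| oak |  | at 25 °C until 15 s, from then on at 75 °C |
| cedar | 25 °C |  |
| maple | 50 °C |  |

1. which flask leads in amount of target, in percent of the substrate charged ("all alike" within 1.5 percentage points) (birch / oak / cedar / maple / all alike)
2. how much target is there at the end, in percent of the substrate charged: birch
3. how much target is there at the end, in percent of the substrate charged: oak
4. how much target is there at the end, in percent of the substrate charged: cedar
5. how much target is there at the end, in percent of the substrate charged: maple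

- at 25 °C the constants are as listed, elsewhere as the activation energies and enthalpies make them

    target + catalyst ⇌ isomer of the product + catalyst, rate k1*[catalyst]*[target] forward; the back reaction follows from the equilibrium constant (K1 = 0.85, k1 = 2.2 L mol⁻¹ s⁻¹, Ea1 = 38.0 kJ mol⁻¹, ΔH1 = −20.0 kJ mol⁻¹)
    isomer of the product ⇌ substrate (k2 = 0.0099 s⁻¹, Ea2 = 88.0 kJ mol⁻¹)
    precatalyst → catalyst (k3 = 0.031 s⁻¹, Ea3 = 86.0 kJ mol⁻¹)
    substrate + catalyst ⇌ target + catalyst, rate k4*[substrate]*[catalyst] forward; the back reaction follows from the equilibrium constant (K4 = 3.2, k4 = 7.3 L mol⁻¹ s⁻¹, Ea4 = 41.0 kJ mol⁻¹, ΔH4 = −52.0 kJ mol⁻¹)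
    catalyst ⇌ dormant form (K5 = 0.60, k5 = 0.0082 s⁻¹, Ea5 = 82.0 kJ mol⁻¹, ΔH5 = −2.00 kJ mol⁻¹)
    (constants at 25 °C)

1. Target forms through two steps, from substrate and from isomer of the product, and both carry c_catalyst as a factor. The rate of target formation is therefore first order in c_catalyst. The bench rule treats the catalysed step from substrate as pseudo-first-order, counts the whole precatalyst charge as catalyst, and calls that step equilibrated after about 3 lifetimes of length 1/(k4·cPC).

2. Applied to cedar, at 25 °C, the lifetime is 27.4 s, so 30 s holds 1.09 lifetimes. Birch, at 75 °C, gets 11.8 lifetimes in the same time, with k4 scaled by its activation energy. The rule calls birch equilibrated and cedar unfinished.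

3. The rule assumes that the catalyst is already present. At 25 °C, the ratio k3/(k4·cPC) is 0.849, so release and the catalysed step it feeds have time scales of like size, and the product k3·t1 is 0.930, so the time of cedar is about one lifetime of release. This is the border: in cedar the rule counts catalyst that is still precatalyst.

4. Cedar needs a count of the catalyst actually delivered. Dormant form is neglected, so c_catalyst = cPC·(1 − exp(−k3·t)). Cedar's count at 30 s is 0.382. This is the catalyst exposure: k4 times the time integral of c_catalyst, or the lifetimes really delivered.

5. At 25 °C, substrate also drains to isomer of the product without catalyst, at 0.0269 s⁻¹, a constant that follows from k2 and the equilibrium constant of that step. The exposure of cedar arrives late, roughly as a ramp, so its mean time is about 20.0 s. Target share is then about exposure × exp(−drain × mean time). This neglects substrate spent on target, target going on to isomer of the product, return from isomer of the product, and the back reactions. For cedar this gives 22.3%. The reckoning stops at 25 °C and gives no number for the hot flasks.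

6. The forecast names maple as the leader, with birch 13.1%, oak 13.1%, cedar 21.5% (18% to 25%) and maple 32.8%. It calls cedar “still kinetically limited at 30 s by slow catalyst release”. For cedar it lies 0.8 percentage points below the reckoning above.

7. The flasks give maple as the leader, with birch 13.1%, oak 13.1%, cedar 21.1% and maple 32.9%.

Cedar at 30.0 s still holds 39.5% of its catalyst charge as precatalyst, and its 21.1% of target compares with the exposure reckoning of 22.3%. Oak read at 12 s is the neighbouring flask, still at 25 °C. Its exposure is 0.0722, and the mean time of 8.00 s turns that into 5.82% of target. That neighbour holds 68.9% of its catalyst charge as precatalyst, 25.2% of isomer of the product and 5.85% of target.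

The constants are made up; no experiment stands behind them.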